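**Plan**

- Numbering: ring A is C1 (bears the methylidene), C2, C3 (OH), C4 (Br), C5 (CMe2), C6 (spiro atom); ring B is C6, C7, C8, C9 (carbinol with CH2Cl), C10 (ketone), C11.
- Enabling feature: in ring B the tertiary carbinol C9 and the ketone C10 form an α-ketol, so the C9–C10 bond joins two carbonyl carbons and can be made by adding an aldehyde-derived acyl anion (C10) to a ketone (C9).
- Retrosynthetic cuts, in order: C–Cl (via the epoxide of the C9 diol); the methylidene carbon–C1 bond (hydroxymethyl anion, enone transposition, reductive allylic transposition); C4–Br and the C3 carbinol (α′-bromination and reduction of a ring A enone); C9–C10 (benzoin); C6–C11 (allylation); C6–C7 (alkylation); this leaves dimedone.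
- Forward: ring A is present from the start as the dimedone vinylogous ester; the C7–C9 arm and then the C11–C10 arm are attached at C6; both terminal alkenes are cleaved; ring B is closed by the carbene-catalysed benzoin; ring A is then elaborated and chlorine enters last.
- Stereochemistry: C6 from ligand-controlled palladium-catalysed decarboxylative allylation; C9 from the chair-like benzoin transition state under control of C6 (matched chiral carbene); C4 by equilibration of the α′-bromo enone beside the spiro centre; C3 by hydride addition anti to the axial C5 methyl, hydroxyl cis to bromine.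

Key step: step 9

Assumption: the matched antipode of the aminoindanol-derived triazolium salt is taken to be (5aS,10bR); the C10 carbinol of step 10 is drawn 10S (hydride anti to C1), and either epimer would serve because C10 returns to the ketone in step 16.

Step 1
Reactants: 1 2-bromoprop-2-en-1-ol
Product: 2 [(2-bromoprop-2-en-1-yl)oxy](tert-butyl)diphenylsilane
Conditions: t-BuPh2SiCl, imidazole, CH2Cl2, 0 → 23 °C
Reagents that add atoms: tert-butyl(chloro)diphenylsilane CC(C)(C)[Si](Cl)(c1ccccc1)c1ccccc1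
Why: Silylation of a primary allylic alcohol with a silyl chloride and imidazole is routine, and the bulky silyl group is chosen to survive the later acid and HF·pyridine steps.

Step 2
Reactants: 2 [(2-bromoprop-2-en-1-yl)oxy](tert-butyl)diphenylsilane
Product: 4 3-({[tert-butyl(diphenyl)silyl]oxy}methyl)but-3-en-1-ol, via vinyllithium 3 (not isolated)
Conditions: t-BuLi (2.1 equiv), Et2O, −78 °C; then BF3·OEt2, oxirane, −78 °C
Reagents that add atoms: oxirane C1CO1
Why: Bromine–lithium exchange gives the 2-lithioallyl ether, which is kept at −78 °C and opens BF3-activated oxirane (organolithium epoxide opening) to the homoallylic alcohol.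

Step 3
Reactants: 4 3-({[tert-butyl(diphenyl)silyl]oxy}methyl)but-3-en-1-ol
Product: 5 tert-butyl[(4-iodo-2-methylidenebutyl)oxy]diphenylsilane
Conditions: I2, PPh3, imidazole, CH2Cl2, 0 °C
Reagents that add atoms: iodine II
Why: Appel-type iodination converts the unhindered primary alcohol into the iodide by SN2 displacement of its oxyphosphonium ion.

Step 4
Reactants: 6 5,5-dimethylcyclohexane-1,3-dione (dimedone)
Product: 7 3-isobutoxy-5,5-dimethylcyclohex-2-en-1-one
Conditions: i-BuOH, TsOH (cat.), PhMe, reflux, Dean–Stark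
Reagents that add atoms: 2-methylpropan-1-ol CC(C)CO
Why: Acid-catalysed condensation of the cyclic 1,3-dione with the alcohol under removal of water gives the vinylogous ester.

Step 5
Reactants: 7 3-isobutoxy-5,5-dimethylcyclohex-2-en-1-one; 5 tert-butyl[(4-iodo-2-methylidenebutyl)oxy]diphenylsilane
Product: 9 racemic 6-[3-(silyloxymethyl)but-3-en-1-yl]-3-isobutoxy-5,5-dimethylcyclohex-2-en-1-one, via lithium enolate 8 (not isolated)
Conditions: LiN(i-Pr)2, THF, −78 °C; then 5, DMPU, −78 → 23 °C
Reagents that add atoms: none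
Why: Kinetic deprotonation of a vinylogous ester takes the α′ hydrogen at C6, and SN2 alkylation of this enolate with the primary iodide (Stork–Danheiser-type α′-alkylation) installs the C7–C9 arm as a racemate, which is of no consequence because C6 is set in step 7.

Step 6
Reactants: 9 racemic 6-alkylated vinylogous ester; 10 allyl chloroformate
Product: 12 allyl enol carbonate of 9 (carbonate on the C1 oxygen, C1=C6 double bond), via lithium enolate 11 (not isolated)
Conditions: LiN(i-Pr)2, TMEDA, THF, −78 °C; then 10, −78 °C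
Reagents that add atoms: none
Why: The hindered tetrasubstituted enolate regenerated at C6 is acylated on oxygen by the chloroformate (enol carbonate formation), and the side chain carries no competing acidic hydrogen.

Step 7
Reactants: 12 allyl enol carbonate
Product: 13 (6S)-6-allyl-6-[3-(silyloxymethyl)but-3-en-1-yl]-3-isobutoxy-5,5-dimethylcyclohex-2-en-1-one
Conditions: Pd2(dba)3 (5 mol%), (R)-(CF3)3-t-BuPHOX [(R)-4-tert-butyl-2-{2-[bis(4-trifluoromethylphenyl)phosphanyl]-5-(trifluoromethyl)phenyl}-4,5-dihydrooxazole] (12.5 mol%), PhMe, 25 °C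
Reagents that add atoms: none
Why: Palladium-catalysed decarboxylative asymmetric allylic alkylation (Tsuji-type): zerovalent palladium ionises the allyl carbonate, CO2 is lost and the prochiral C6 enolate is allylated inside the chiral phosphinooxazoline–palladium ion pair, the R ligand being the antipode that places the allyl group on the face giving the 6S ketone, which is C6 of the target.

Step 8
Reactants: 13 (6S)-diene
Product: 15 2-[(1S)-1-(4-silyloxy-3-oxobutyl)-4-isobutoxy-6,6-dimethyl-2-oxocyclohex-3-en-1-yl]acetaldehyde, via tetraol 14 (not isolated)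
Conditions: OsO4 (4 mol%), NMO, acetone/H2O, 0 °C; then NaIO4, THF/pH 7 buffer, 0 °C
Reagents that add atoms: osmium tetroxide O=[Os](=O)(=O)=O (catalytic oxygen carrier); 4-methylmorpholine N-oxide C[N+]1([O-])CCOCC1
Why: Lemieux–Johnson-type dihydroxylation and glycol cleavage: OsO4 should attack the two terminal alkenes in preference to the conjugated, trisubstituted vinylogous ester alkene, and NaIO4 cleaves both diols to give the C10 aldehyde and the C9 ketone without touching C6.

Step 9
Reactants: 15 keto aldehyde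
Product: 16 (6S,9R)-9-(silyloxymethyl)-9-hydroxy-3-isobutoxy-5,5-dimethylspiro[5.5]undec-2-ene-1,10-dione
Conditions: (5aS,10bR)-N-C6F5 aminoindanol-derived triazolium tetrafluoroborate (20 mol%), Et3N, PhMe, 23 °C
Reagents that add atoms: none
Why: The free carbene adds to the C10 aldehyde and proton transfer gives the nucleophilic enaminol (acyl anion equivalent), which attacks the C9 ketone and then releases the carbene from the tertiary alkoxide. The closest known reaction is the triazolium-catalysed intramolecular crossed aldehyde–ketone benzoin cyclisation to six-membered tertiary α-ketols. Ring B closes in a 6-exo-trig mode by forming C9–C10. The new stereocentre C9 is controlled by a chair-like transition state in which the bulky C5 branch at C6 and the silyloxymethyl group are equatorial and the developing alkoxide is axial and hydrogen-bonded to the enaminol hydroxyl, which puts the C9 oxygen cis to C5 (9R here, the arrangement of the target), and the matched chiral carbene reinforces this. The step needs the crossed sense and suppression of aldol pathways: only the aldehyde can form the enaminol, the α-silyloxy ketone is the most electrophilic acceptor, the vinylogous ester carbonyl is a poor electrophile that could close only a four-membered ring, and the weak amine base should not enolise the carbonyls appreciably.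

Step 10
Reactants: 16 spiro α-ketol
Product: 17 (6S,9R,10S)-9-(silyloxymethyl)-9,10-dihydroxy-3-isobutoxy-5,5-dimethylspiro[5.5]undec-2-en-1-one
Conditions: NaBH4, MeOH, −20 → 0 °C
Reagents that add atoms: none
Why: Borohydride reduction of the α-hydroxy ketone masks C10 (the vinylogous ester is inert to NaBH4); hydride should enter anti to the axial C1 branch, guided by the C9 hydroxyl, to give the trans diol, a centre that is erased again in step 16.

Step 11
Reactants: 17 trans diol
Product: 18 (6S,9R,10S)-9-(silyloxymethyl)-9,10-bis(triethylsilyloxy)-3-isobutoxy-5,5-dimethylspiro[5.5]undec-2-en-1-one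
Conditions: Et3SiOTf (3 equiv), 2,6-lutidine, CH2Cl2, −78 → 0 °C
Reagents that add atoms: triethylsilyl trifluoromethanesulfonate CC[Si](CC)(CC)OS(=O)(=O)C(F)(F)F
Why: A silyl triflate with a hindered pyridine base silylates the secondary and the tertiary alcohol alike, so that no hydroxyl is free during the organometallic and enolate steps.

Step 12
Reactants: 19 (4-methoxyphenyl)methanol
Product: 20 tributyl{[(4-methoxybenzyl)oxy]methyl}stannane
Conditions: NaH, Bu3SnCH2I, THF/DMF, 0 → 23 °C
Reagents that add atoms: tributyl(iodomethyl)stannane CCCC[Sn](CCCC)(CCCC)CI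
Why: Williamson etherification of the alkoxide with the iodomethylstannane gives the tin precursor of a hydroxymethyl anion equivalent.

Step 13
Reactants: 18 bis(triethylsilyl) ether; 20 tributyl{[(4-methoxybenzyl)oxy]methyl}stannane
Product: 23 (6S,9R,10S)-1-{[(4-methoxybenzyl)oxy]methyl}-5,5-dimethyl-9-(silyloxymethyl)-9,10-bis(triethylsilyloxy)spiro[5.5]undec-1-en-3-one, via alkoxymethyllithium 21 (not isolated), via tertiary carbinol 22 (not isolated)
Conditions: 20 (2.5 equiv), n-BuLi, THF, −78 °C; CeCl3, −78 °C; then 18, −78 → −30 °C; then 1 M HCl, THF, 0 °C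
Reagents that add atoms: water O
Why: Stork–Danheiser transposition: tin–lithium exchange gives the α-alkoxymethyllithium, whose organocerium form adds 1,2 to the hindered C1 carbonyl without enolisation, and dilute acid ionises the tertiary carbinol and hydrolyses the enol ether to the enone with the ketone at C3 (the transient C1 stereocentre is lost).

Step 14
Reactants: 23 ring A enone
Product: 25 (4RS,6R,9R,10S)-4-bromo enone (C4 epimers), via silyl dienol ether 24 (not isolated)
Conditions: Me3SiCl, LiN(i-Pr)2 (in situ quench), THF, −78 °C; then NBS, THF, −78 → 0 °C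
Reagents that add atoms: N-bromosuccinimide O=C1CCC(=O)N1Br
Why: Kinetic deprotonation of the enone removes the α′ hydrogen at C4, and the cross-conjugated silyl dienol ether is brominated by NBS at C4 (α′-bromination via a silyl enol ether); the C4 configuration is not yet controlled and is corrected in step 16.

Step 15
Reactants: 25 bromo enone bis(triethylsilyl) ether
Product: 26 (4RS,6R,9R,10S)-4-bromo-9,10-dihydroxy enone
Conditions: HF·pyridine, pyridine, THF, 0 → 23 °C
Reagents that add atoms: none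
Why: Buffered HF·pyridine cleaves the two triethylsilyl ethers, while the primary tert-butyldiphenylsilyl ether, the PMB ether and the bromo enone should remain.

Step 16
Reactants: 26 bromo enone diol
Product: 28 (4R,6R,9R)-4-bromo-9-hydroxy-1-{[(4-methoxybenzyl)oxy]methyl}-5,5-dimethyl-9-(silyloxymethyl)spiro[5.5]undec-1-ene-3,10-dione, via epimeric bromo ketol 27 (not isolated)
Conditions: Dess–Martin periodinane, CH2Cl2, 0 → 23 °C; then Et3N, 23 °C
Reagents that add atoms: none
Why: Dess–Martin oxidation touches only the secondary C10 carbinol (the tertiary C9 hydroxyl cannot be oxidised), and the amine then equilibrates the acidic α′-bromo ketone centre through its enol, so that with C10 trigonal the half-chair with equatorial bromine cis to C11 and C7 axial on ring A should prevail, which is the 4R epimer.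

Step 17
Reactants: 28 (4R)-bromo enone ketol
Product: 29 (3S,4R,6R,9R)-4-bromo-3,9-dihydroxy-1-{[(4-methoxybenzyl)oxy]methyl}-5,5-dimethyl-9-(silyloxymethyl)spiro[5.5]undec-1-en-10-one
Conditions: LiBH(s-Bu)3, THF, −78 °C
Reagents that add atoms: none
Why: 1,2-Reduction of a β,β-disubstituted enone by a bulky trialkylborohydride: hydride should reach C3 anti to the axial C5 methyl, which places the new hydroxyl cis to the equatorial bromine (3S), while the C10 ketone, flanked by the fully substituted C9 and screened by C1, should be too hindered to react at −78 °C.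

Step 18
Reactants: 29 bromohydrin PMB ether
Product: 30 (3S,4R,6R,9R)-4-bromo-3,9-dihydroxy-1-(hydroxymethyl)-5,5-dimethyl-9-(silyloxymethyl)spiro[5.5]undec-1-en-10-one
Conditions: DDQ, CH2Cl2/pH 7 buffer, 0 °C
Reagents that add atoms: none
Why: Oxidative cleavage of the PMB ether by DDQ (benzylic hydride abstraction, then hydrolysis) frees the primary allylic alcohol without touching the silyl ether or the bromohydrin.

Step 19
Reactants: 30 primary allylic alcohol
Product: 33 (3S,4R,6R,9R)-4-bromo-3,9-dihydroxy-5,5-dimethyl-1-methylidene-9-(silyloxymethyl)spiro[5.5]undecan-10-one, via sulfonylhydrazine adduct 31 (not isolated), via allylic diazene 32 (not isolated)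
Conditions: 2-O2NC6H4SO2NHNH2, PPh3, DEAD, THF, −30 → 23 °C
Reagents that add atoms: none
Why: Reductive 1,3-transposition of an allylic alcohol: Mitsunobu alkylation of the sulfonylhydrazide by the primary allylic alcohol (the hindered secondary C3 and tertiary C9 hydroxyls should not compete), loss of sulfinic acid to the monoalkyl diazene and retro-ene loss of N2 deliver hydrogen to C2 and move the double bond to the exocyclic position.

Step 20
Reactants: 33 silyl ether
Product: 34 (3S,4R,6R,9R)-4-bromo-3,9-dihydroxy-9-(hydroxymethyl)-5,5-dimethyl-1-methylidenespiro[5.5]undecan-10-one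
Conditions: Bu4NF, AcOH, THF, 0 → 23 °C
Reagents that add atoms: none
Why: Fluoride cleaves the remaining silyl ether, and buffering with acetic acid keeps the α-ketol and the cis-bromohydrin from base-induced reactions.

Step 21
Reactants: 34 triol
Product: 36 (3S,4R,6R,9R)-4-bromo-3-hydroxy-5,5-dimethyl-1-methylidenespiro[5.5]undecan-10-one with an oxirane spiro-fused at C9 (C9–O–CH2), via primary tosylate 35 (not isolated)
Conditions: TsCl, Et3N, Bu2SnO (2 mol%), CH2Cl2, 23 °C; then DBU, 0 °C
Reagents that add atoms: none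
Why: Tin-catalysed sulfonylation is selective for the primary hydroxyl of a terminal 1,2-diol, and the tertiary alkoxide then closes the epoxide by intramolecular SN2 displacement at the methylene carbon, so the C9 configuration is kept.

Step 22
Reactants: 36 spiro-epoxide
Product: 37 (3S,4R,6R,9S)-4-bromo-9-(chloromethyl)-3,9-dihydroxy-5,5-dimethyl-1-methylidenespiro[5.5]undecan-10-one (target)
Conditions: LiCl, AcOH, THF, 23 °C
Reagents that add atoms: lithium chloride [Li+].[Cl-]
Why: Acid-assisted opening of the α,β-epoxy ketone by chloride (SN2 at the unhindered methylene carbon) gives the primary chloride and the tertiary alcohol with C9 untouched; the descriptor becomes 9S only because CH2Cl outranks C10.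

**Compound list**

1 | 2-bromoprop-2-en-1-ol | C=C(Br)CO | starting material
2 | [(2-bromoprop-2-en-1-yl)oxy](tert-butyl)diphenylsilane | C=C(Br)CO[Si](c1ccccc1)(c1ccccc1)C(C)(C)C | intermediate
3 | [3-{[tert-butyl(diphenyl)silyl]oxy}prop-1-en-2-yl]lithium (formed in the flask) | [Li]C(=C)CO[Si](c1ccccc1)(c1ccccc1)C(C)(C)C | intermediate
4 | 3-({[tert-butyl(diphenyl)silyl]oxy}methyl)but-3-en-1-ol | C=C(CCO)CO[Si](c1ccccc1)(c1ccccc1)C(C)(C)C | intermediate
5 | tert-butyl[(4-iodo-2-methylidenebutyl)oxy]diphenylsilane | C=C(CCI)CO[Si](c1ccccc1)(c1ccccc1)C(C)(C)C | intermediate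
6 | 5,5-dimethylcyclohexane-1,3-dione (dimedone) | CC1(C)CC(=O)CC(=O)C1 | starting material
7 | 3-isobutoxy-5,5-dimethylcyclohex-2-en-1-one | CC(C)COC1=CC(=O)CC(C)(C)C1 | intermediate
8 | lithium 5-isobutoxy-3,3-dimethylcyclohexa-1,5-dien-1-olate (α′-enolate of 7, formed in the flask) | [Li]OC1=CC(C)(C)CC(OCC(C)C)=C1 | intermediate
9 | racemic 6-[3-({[tert-butyl(diphenyl)silyl]oxy}methyl)but-3-en-1-yl]-3-isobutoxy-5,5-dimethylcyclohex-2-en-1-one | O=C1C=C(OCC(C)C)CC(C)(C)C1CCC(=C)CO[Si](c2ccccc2)(c3ccccc3)C(C)(C)C | intermediate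
10 | prop-2-en-1-yl carbonochloridate (allyl chloroformate) | C=CCOC(Cl)=O | starting material
11 | lithium 2-[3-({[tert-butyl(diphenyl)silyl]oxy}methyl)but-3-en-1-yl]-5-isobutoxy-3,3-dimethylcyclohexa-1,5-dien-1-olate (enolate of 9, formed in the flask) | [Li]OC1=C(CCC(=C)CO[Si](c2ccccc2)(c3ccccc3)C(C)(C)C)C(C)(C)CC(OCC(C)C)=C1 | intermediate
12 | prop-2-en-1-yl 2-[3-({[tert-butyl(diphenyl)silyl]oxy}methyl)but-3-en-1-yl]-5-isobutoxy-3,3-dimethylcyclohexa-1,5-dien-1-yl carbonate | C=CCOC(=O)OC1=C(CCC(=C)CO[Si](c2ccccc2)(c3ccccc3)C(C)(C)C)C(C)(C)CC(OCC(C)C)=C1 | intermediate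
13 | (6S)-6-(prop-2-en-1-yl)-6-[3-({[tert-butyl(diphenyl)silyl]oxy}methyl)but-3-en-1-yl]-3-isobutoxy-5,5-dimethylcyclohex-2-en-1-one | O=C1C=C(OCC(C)C)CC(C)(C)[C@@]1(CC=C)CCC(=C)CO[Si](c2ccccc2)(c3ccccc3)C(C)(C)C | intermediate
14 | (6S)-6-(2,3-dihydroxypropyl)-6-[3,4-dihydroxy-3-({[tert-butyl(diphenyl)silyl]oxy}methyl)butyl]-3-isobutoxy-5,5-dimethylcyclohex-2-en-1-one (mixture at the two new carbinol carbons, formed in the flask) | O=C1C=C(OCC(C)C)CC(C)(C)[C@@]1(CC(O)CO)CCC(O)(CO)CO[Si](c2ccccc2)(c3ccccc3)C(C)(C)C | intermediate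
15 | 2-[(1S)-1-(4-{[tert-butyl(diphenyl)silyl]oxy}-3-oxobutyl)-4-isobutoxy-6,6-dimethyl-2-oxocyclohex-3-en-1-yl]acetaldehyde | O=C1C=C(OCC(C)C)CC(C)(C)[C@@]1(CC=O)CCC(=O)CO[Si](c2ccccc2)(c3ccccc3)C(C)(C)C | intermediate
16 | (6S,9R)-9-({[tert-butyl(diphenyl)silyl]oxy}methyl)-9-hydroxy-3-isobutoxy-5,5-dimethylspiro[5.5]undec-2-ene-1,10-dione | O=C1C=C(OCC(C)C)CC(C)(C)[C@@]12CC[C@@](O)(CO[Si](c3ccccc3)(c4ccccc4)C(C)(C)C)C(=O)C2 | intermediate
17 | (6S,9R,10S)-9-({[tert-butyl(diphenyl)silyl]oxy}methyl)-9,10-dihydroxy-3-isobutoxy-5,5-dimethylspiro[5.5]undec-2-en-1-one | O=C1C=C(OCC(C)C)CC(C)(C)[C@@]12CC[C@@](O)(CO[Si](c3ccccc3)(c4ccccc4)C(C)(C)C)[C@@H](O)C2 | intermediate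
18 | (6S,9R,10S)-9-({[tert-butyl(diphenyl)silyl]oxy}methyl)-9,10-bis(triethylsilyloxy)-3-isobutoxy-5,5-dimethylspiro[5.5]undec-2-en-1-one | O=C1C=C(OCC(C)C)CC(C)(C)[C@@]12CC[C@@](O[Si](CC)(CC)CC)(CO[Si](c3ccccc3)(c4ccccc4)C(C)(C)C)[C@@H](O[Si](CC)(CC)CC)C2 | intermediate
19 | (4-methoxyphenyl)methanol | COc1ccc(CO)cc1 | starting material
20 | tributyl{[(4-methoxybenzyl)oxy]methyl}stannane | COc1ccc(COC[Sn](CCCC)(CCCC)CCCC)cc1 | intermediate
21 | {[(4-methoxybenzyl)oxy]methyl}lithium (formed in the flask) | [Li]COCc1ccc(OC)cc1 | intermediate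
22 | (6S,9R,10S)-1-hydroxy-1-{[(4-methoxybenzyl)oxy]methyl}-3-isobutoxy-5,5-dimethyl-9-({[tert-butyl(diphenyl)silyl]oxy}methyl)-9,10-bis(triethylsilyloxy)spiro[5.5]undec-2-ene (C1 epimers, formed in the flask) | OC1(COCc5ccc(OC)cc5)C=C(OCC(C)C)CC(C)(C)[C@@]12CC[C@@](O[Si](CC)(CC)CC)(CO[Si](c3ccccc3)(c4ccccc4)C(C)(C)C)[C@@H](O[Si](CC)(CC)CC)C2 | intermediate
23 | (6S,9R,10S)-1-{[(4-methoxybenzyl)oxy]methyl}-5,5-dimethyl-9-({[tert-butyl(diphenyl)silyl]oxy}methyl)-9,10-bis(triethylsilyloxy)spiro[5.5]undec-1-en-3-one | C1(COCc5ccc(OC)cc5)=CC(=O)CC(C)(C)[C@@]12CC[C@@](O[Si](CC)(CC)CC)(CO[Si](c3ccccc3)(c4ccccc4)C(C)(C)C)[C@@H](O[Si](CC)(CC)CC)C2 | intermediate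
24 | (6S,9R,10S)-1-{[(4-methoxybenzyl)oxy]methyl}-5,5-dimethyl-3-(trimethylsilyloxy)-9-({[tert-butyl(diphenyl)silyl]oxy}methyl)-9,10-bis(triethylsilyloxy)spiro[5.5]undeca-1,3-diene (formed in the flask) | C1(COCc5ccc(OC)cc5)=CC(O[Si](C)(C)C)=CC(C)(C)[C@@]12CC[C@@](O[Si](CC)(CC)CC)(CO[Si](c3ccccc3)(c4ccccc4)C(C)(C)C)[C@@H](O[Si](CC)(CC)CC)C2 | intermediate
25 | (4RS,6R,9R,10S)-4-bromo-1-{[(4-methoxybenzyl)oxy]methyl}-5,5-dimethyl-9-({[tert-butyl(diphenyl)silyl]oxy}methyl)-9,10-bis(triethylsilyloxy)spiro[5.5]undec-1-en-3-one (C4 epimers; the C6 descriptor is R from here on only because C5 now outranks C1) | C1(COCc5ccc(OC)cc5)=CC(=O)C(Br)C(C)(C)[C@@]12CC[C@@](O[Si](CC)(CC)CC)(CO[Si](c3ccccc3)(c4ccccc4)C(C)(C)C)[C@@H](O[Si](CC)(CC)CC)C2 | intermediate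
26 | (4RS,6R,9R,10S)-4-bromo-9,10-dihydroxy-1-{[(4-methoxybenzyl)oxy]methyl}-5,5-dimethyl-9-({[tert-butyl(diphenyl)silyl]oxy}methyl)spiro[5.5]undec-1-en-3-one (C4 epimers) | C1(COCc5ccc(OC)cc5)=CC(=O)C(Br)C(C)(C)[C@@]12CC[C@@](O)(CO[Si](c3ccccc3)(c4ccccc4)C(C)(C)C)[C@@H](O)C2 | intermediate
27 | (4RS,6R,9R)-4-bromo-9-hydroxy-1-{[(4-methoxybenzyl)oxy]methyl}-5,5-dimethyl-9-({[tert-butyl(diphenyl)silyl]oxy}methyl)spiro[5.5]undec-1-ene-3,10-dione (C4 epimers, formed in the flask) | C1(COCc5ccc(OC)cc5)=CC(=O)C(Br)C(C)(C)[C@@]12CC[C@@](O)(CO[Si](c3ccccc3)(c4ccccc4)C(C)(C)C)C(=O)C2 | intermediate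
28 | (4R,6R,9R)-4-bromo-9-hydroxy-1-{[(4-methoxybenzyl)oxy]methyl}-5,5-dimethyl-9-({[tert-butyl(diphenyl)silyl]oxy}methyl)spiro[5.5]undec-1-ene-3,10-dione | C1(COCc5ccc(OC)cc5)=CC(=O)[C@H](Br)C(C)(C)[C@@]12CC[C@@](O)(CO[Si](c3ccccc3)(c4ccccc4)C(C)(C)C)C(=O)C2 | intermediate
29 | (3S,4R,6R,9R)-4-bromo-3,9-dihydroxy-1-{[(4-methoxybenzyl)oxy]methyl}-5,5-dimethyl-9-({[tert-butyl(diphenyl)silyl]oxy}methyl)spiro[5.5]undec-1-en-10-one | C1(COCc5ccc(OC)cc5)=C[C@H](O)[C@H](Br)C(C)(C)[C@@]12CC[C@@](O)(CO[Si](c3ccccc3)(c4ccccc4)C(C)(C)C)C(=O)C2 | intermediate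
30 | (3S,4R,6R,9R)-4-bromo-3,9-dihydroxy-1-(hydroxymethyl)-5,5-dimethyl-9-({[tert-butyl(diphenyl)silyl]oxy}methyl)spiro[5.5]undec-1-en-10-one | C1(CO)=C[C@H](O)[C@H](Br)C(C)(C)[C@@]12CC[C@@](O)(CO[Si](c3ccccc3)(c4ccccc4)C(C)(C)C)C(=O)C2 | intermediate
31 | N-{[(3S,4R,6R,9R)-4-bromo-3,9-dihydroxy-5,5-dimethyl-10-oxo-9-({[tert-butyl(diphenyl)silyl]oxy}methyl)spiro[5.5]undec-1-en-1-yl]methyl}-2-nitrobenzenesulfonohydrazide, alkylated at the sulfonamide nitrogen (formed in the flask) | NN(CC1=C[C@H](O)[C@H](Br)C(C)(C)[C@@]12CC[C@@](O)(CO[Si](c3ccccc3)(c4ccccc4)C(C)(C)C)C(=O)C2)S(=O)(=O)c5ccccc5[N+](=O)[O-] | intermediate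
32 | (3S,4R,6R,9R)-4-bromo-1-(diazenylmethyl)-3,9-dihydroxy-5,5-dimethyl-9-({[tert-butyl(diphenyl)silyl]oxy}methyl)spiro[5.5]undec-1-en-10-one (formed in the flask) | N=NCC1=C[C@H](O)[C@H](Br)C(C)(C)[C@@]12CC[C@@](O)(CO[Si](c3ccccc3)(c4ccccc4)C(C)(C)C)C(=O)C2 | intermediate
33 | (3S,4R,6R,9R)-4-bromo-3,9-dihydroxy-5,5-dimethyl-1-methylidene-9-({[tert-butyl(diphenyl)silyl]oxy}methyl)spiro[5.5]undecan-10-one | C=C1C[C@H](O)[C@H](Br)C(C)(C)[C@@]12CC[C@@](O)(CO[Si](c3ccccc3)(c4ccccc4)C(C)(C)C)C(=O)C2 | intermediate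
34 | (3S,4R,6R,9R)-4-bromo-3,9-dihydroxy-9-(hydroxymethyl)-5,5-dimethyl-1-methylidenespiro[5.5]undecan-10-one | C=C1C[C@H](O)[C@H](Br)C(C)(C)[C@@]12CC[C@@](O)(CO)C(=O)C2 | intermediate
35 | [(3S,4R,6R,9R)-4-bromo-3,9-dihydroxy-5,5-dimethyl-1-methylidene-10-oxospiro[5.5]undecan-9-yl]methyl 4-methylbenzenesulfonate (formed in the flask) | C=C1C[C@H](O)[C@H](Br)C(C)(C)[C@@]12CC[C@@](O)(COS(=O)(=O)c3ccc(C)cc3)C(=O)C2 | intermediate
36 | (3S,4R,6R,9R)-4-bromo-3-hydroxy-5,5-dimethyl-1-methylidenespiro[5.5]undecan-10-one with an oxirane spiro-fused at C9 (C9–O–CH2) | C=C1C[C@H](O)[C@H](Br)C(C)(C)[C@@]12CC[C@@]3(CO3)C(=O)C2 | intermediate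
37 | (3S,4R,6R,9S)-4-bromo-9-(chloromethyl)-3,9-dihydroxy-5,5-dimethyl-1-methylidenespiro[5.5]undecan-10-one | C=C1C[C@H](O)[C@H](Br)C(C)(C)[C@@]12CC[C@@](O)(CCl)C(=O)C2 | target

**Totals and risks**

Total step count: 22. Longest linear sequence: 20 steps (steps 1–3, 5–11 and 13–22, from 2-bromoprop-2-en-1-ol).

The three steps most likely to fail:

Step 9. The keto aldehyde may cyclise by aldol pathways or dimerise instead of undergoing the crossed benzoin, or the ketone face may be chosen poorly, so that C9 forms as a mixture. The fallback sets out from 13 and builds ring B by metathesis instead. Ring-closing metathesis of the allyl and the 1,1-disubstituted alkene with second-generation Grubbs catalyst should give the spiro cyclohexene F1. Dihydroxylation with OsO4/NMO from the face anti to the axial C1 branch should give the cis diol F2, with the C9 oxygen cis to C5. Dess–Martin oxidation of its secondary hydroxyl comes back to the route at 16.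

Step 16. The equilibrium at C4 may not favour the 4R bromide strongly enough, or the α′-bromo enone may suffer base-induced side reactions during epimerisation. The fallback sets out from 27 and replaces thermodynamic control by catalyst control. Asymmetric ketone hydrogenation with RuCl2(xylbinap)(daipen) (matched ligand pair, as whichever enantiomer delivers the 3S carbinol), K2CO3 and H2 in i-PrOH is run under dynamic kinetic resolution. The base keeps C4 epimerising while the catalyst reduces the enone carbonyl of one epimer to the cis bromohydrin. This comes back to the route at 29 and makes no new isolated compound (F0).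

Step 17. The borohydride may over-reduce, attacking the C10 ketone as well as C3. The fallback sets out from 28 and accepts reduction of both carbonyls. NaBH4/CeCl3 in MeOH should give the triol F3. Et3SiCl/imidazole should silylate only the unhindered allylic C3 hydroxyl, giving the silyl ether F4. Dess–Martin oxidation of the C10 carbinol gives the ketone F5. HF·pyridine then removes the C3 silyl group and comes back to the route at 29.

**Further compounds**

F1 | step 9 | (6S)-9-({[tert-butyl(diphenyl)silyl]oxy}methyl)-3-isobutoxy-5,5-dimethylspiro[5.5]undeca-2,9-dien-1-one | O=C1C=C(OCC(C)C)CC(C)(C)[C@@]12CCC(CO[Si](c3ccccc3)(c4ccccc4)C(C)(C)C)=CC2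
F2 | step 9 | (6S,9R,10R)-9-({[tert-butyl(diphenyl)silyl]oxy}methyl)-9,10-dihydroxy-3-isobutoxy-5,5-dimethylspiro[5.5]undec-2-en-1-one | O=C1C=C(OCC(C)C)CC(C)(C)[C@@]12CC[C@@](O)(CO[Si](c3ccccc3)(c4ccccc4)C(C)(C)C)[C@H](O)C2
F0 | step 16 | none | none
F3 | step 17 | (3S,4R,6R,9R)-4-bromo-1-{[(4-methoxybenzyl)oxy]methyl}-5,5-dimethyl-9-({[tert-butyl(diphenyl)silyl]oxy}methyl)spiro[5.5]undec-1-ene-3,9,10-triol (C10 epimers) | C1(COCc5ccc(OC)cc5)=C[C@H](O)[C@H](Br)C(C)(C)[C@@]12CC[C@@](O)(CO[Si](c3ccccc3)(c4ccccc4)C(C)(C)C)C(O)C2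
F4 | step 17 | (3S,4R,6R,9R)-4-bromo-1-{[(4-methoxybenzyl)oxy]methyl}-5,5-dimethyl-3-(triethylsilyloxy)-9-({[tert-butyl(diphenyl)silyl]oxy}methyl)spiro[5.5]undec-1-ene-9,10-diol (C10 epimers) | C1(COCc5ccc(OC)cc5)=C[C@H](O[Si](CC)(CC)CC)[C@H](Br)C(C)(C)[C@@]12CC[C@@](O)(CO[Si](c3ccccc3)(c4ccccc4)C(C)(C)C)C(O)C2
F5 | step 17 | (3S,4R,6R,9R)-4-bromo-9-hydroxy-1-{[(4-methoxybenzyl)oxy]methyl}-5,5-dimethyl-3-(triethylsilyloxy)-9-({[tert-butyl(diphenyl)silyl]oxy}methyl)spiro[5.5]undec-1-en-10-one | C1(COCc5ccc(OC)cc5)=C[C@H](O[Si](CC)(CC)CC)[C@H](Br)C(C)(C)[C@@]12CC[C@@](O)(CO[Si](c3ccccc3)(c4ccccc4)C(C)(C)C)C(=O)C2
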